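Furanone atoms are numbered O1, C2 (carbonyl), C3, C4, C5. Everything rests on cutting C2 from C3. Because C4 carries only an exocyclic CH2OH, the ring can be reached through a tetronic acid (C4–OH, later exchanged for CH2OH by cross-coupling), whose C3 is the enolate carbon of a methyl ketone. Carbon dioxide is first fixed on an (S)-propargylic alcohol as a 4-methylene-1,3-dioxolan-2-one, a temporary ring absent from the target that ties C2 to O1 and masks the C4 ketone as an enol carbonate. In the key step alkoxide opens this ring to a regiodefined C3 enolate, which closes the furanone by C-acylation at C2 in the same flask, leaving C5 untouched.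

Key step: step 12

Remark: the primary allylic hydroxyl set free in step 10 is carried unprotected, and steps 11 to 14 are chosen so that they should tolerate it.

Step 1
Reactants: 1 dihydro-β-ionone [4-(2,6,6-trimethylcyclohex-1-en-1-yl)butan-2-one]
Product: 3 2-(but-3-yn-1-yl)-1,3,3-trimethylcyclohex-1-ene, via enol phosphate 2 (not isolated)
Conditions: LiN(iPr)2 (1.1 equiv), THF, −78 °C; ClP(O)(OEt)2, −78 → 25 °C; then LiN(iPr)2 (2.3 equiv), −78 → 25 °C; aq. NH4Cl
Reagents that add atoms: none
Why: Kinetic enolisation on the methyl side, O-phosphorylation and base-induced elimination of the enol phosphate (Negishi alkyne synthesis from methyl ketones) should give the terminal alkyne without touching the tetrasubstituted ring alkene.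

Step 2
Reactants: 3 2-(but-3-yn-1-yl)-1,3,3-trimethylcyclohex-1-ene
Product: 5 (E)-4-methyl-6-(2,6,6-trimethylcyclohex-1-en-1-yl)hex-3-en-1-ol, via alkenylalane 4 (not isolated)
Conditions: Me3Al (2 equiv), Cp2ZrCl2 (0.25 equiv), CH2Cl2, 0 → 25 °C; volatiles removed; n-BuLi, THF/hexane, −78 °C; ethylene oxide, −78 → 0 °C; 1 M HCl
Reagents that add atoms: trimethylaluminium C[Al](C)C; ethylene oxide C1CO1
Why: Zirconium-catalysed carboalumination (Negishi) adds methyl and aluminium syn across the alkyne with methyl on the internal carbon, and the derived alanate opens the epoxide with retention at the alkenyl carbon, which should fix the (E)-trisubstituted alkene.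

Step 3
Reactants: 5 (E)-4-methyl-6-(2,6,6-trimethylcyclohex-1-en-1-yl)hex-3-en-1-ol
Product: 6 2-[(E)-6-iodo-3-methylhex-3-en-1-yl]-1,3,3-trimethylcyclohex-1-ene
Conditions: I2, PPh3, imidazole, CH2Cl2, 0 → 25 °C
Reagents that add atoms: iodine II
Why: Appel-type iodination displaces the activated primary hydroxyl by SN2, and the homoallylic position rules out allylic transposition.

Step 4
Reactants: 6 2-[(E)-6-iodo-3-methylhex-3-en-1-yl]-1,3,3-trimethylcyclohex-1-ene; 7 ethyl (triphenylphosphoranylidene)acetate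
Product: 9 ethyl (E)-6-methyl-8-(2,6,6-trimethylcyclohex-1-en-1-yl)-2-(triphenylphosphoranylidene)oct-5-enoate, via phosphonium iodide 8 (not isolated)
Conditions: MeCN, 80 °C; then 2 M NaOH, CH2Cl2, 25 °C
Reagents that add atoms: none
Why: C-Alkylation of the stabilised phosphorane by the primary iodide (SN2) followed by deprotonation of the phosphonium salt should give the α-substituted stabilised ylide needed for an (E)-selective Wittig reaction.

Step 5
Reactants: 10 (S)-3-hydroxydihydrofuran-2(3H)-one [(S)-α-hydroxy-γ-butyrolactone]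
Product: 11 (S)-3-(triethylsilyloxy)dihydrofuran-2(3H)-one
Conditions: Et3SiCl, imidazole, CH2Cl2, 0 → 25 °C
Reagents that add atoms: chlorotriethylsilane CC[Si](Cl)(CC)CC
Why: Standard O-silylation; the chiral-pool carbinol carbon becomes C5 of the target, its carbonyl neighbour becomes C4 and its configuration is not touched.

Step 6
Reactants: 11 (S)-3-(triethylsilyloxy)dihydrofuran-2(3H)-one
Product: 12 (3S)-3-(triethylsilyloxy)tetrahydrofuran-2-ol (anomer mixture)
Conditions: iBu2AlH (1.1 equiv), CH2Cl2, −78 °C; aq. KNaC4H4O6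
Reagents that add atoms: none
Why: Partial reduction of a lactone to the lactol with iBu2AlH at low temperature, where the tetrahedral aluminium alkoxide is stable until work-up.

Step 7
Reactants: 12 (3S)-3-(triethylsilyloxy)tetrahydrofuran-2-ol
Product: 13 (S)-3-(triethylsilyloxy)pent-4-yn-1-ol
Conditions: dimethyl (1-diazo-2-oxopropyl)phosphonate, K2CO3, MeOH, 0 → 25 °C
Reagents that add atoms: dimethyl (1-diazo-2-oxopropyl)phosphonate COP(=O)(OC)C(=[N+]=[N-])C(C)=O
Why: Seyferth–Gilbert homologation with the Ohira–Bestmann reagent acts on the open hydroxy-aldehyde form of the lactol and turns the former lactone carbon (C4) into the internal alkyne carbon, with the new terminal carbon becoming C3.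

Step 8
Reactants: 13 (S)-3-(triethylsilyloxy)pent-4-yn-1-ol
Product: 14 (S)-3-(triethylsilyloxy)pent-4-ynal
Conditions: Dess–Martin periodinane, NaHCO3, CH2Cl2, 0 → 25 °C
Reagents that add atoms: none
Why: Buffered Dess–Martin oxidation should give the β-silyloxy aldehyde without elimination or epimerisation.

Step 9
Reactants: 14 (S)-3-(triethylsilyloxy)pent-4-ynal; 9 ethyl (E)-6-methyl-8-(2,6,6-trimethylcyclohex-1-en-1-yl)-2-(triphenylphosphoranylidene)oct-5-enoate
Product: 15 ethyl (2E,5S)-2-[(3E)-4-methyl-6-(2,6,6-trimethylcyclohex-1-en-1-yl)hex-3-en-1-yl]-5-(triethylsilyloxy)hept-2-en-6-ynoate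
Conditions: toluene, 25 → 50 °C
Reagents that add atoms: none
Why: Wittig olefination with an α-branched stabilised ylide is expected to place the ester trans to the aldehyde-derived chain, which is the geometry of the target alkene once the ester has become CH2OH.

Step 10
Reactants: 15 ethyl (2E,5S)-2-[(3E)-4-methyl-6-(2,6,6-trimethylcyclohex-1-en-1-yl)hex-3-en-1-yl]-5-(triethylsilyloxy)hept-2-en-6-ynoate
Product: 17 (3S,5E,9E)-6-(hydroxymethyl)-10-methyl-12-(2,6,6-trimethylcyclohex-1-en-1-yl)dodeca-5,9-dien-1-yn-3-ol, via triethylsilyl ether 16 (not isolated)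
Conditions: iBu2AlH (2.5 equiv), CH2Cl2, −78 °C; MeOH quench; then 1 M HCl, THF, 0 → 25 °C
Reagents that add atoms: none
Why: 1,2-Reduction of the conjugated ester by iBu2AlH gives the allylic alcohol without touching the alkyne, and the dilute acid of the work-up cleaves the labile triethylsilyl ether (ester reduction followed by acidic desilylation).

Step 11
Reactants: 17 (3S,5E,9E)-6-(hydroxymethyl)-10-methyl-12-(2,6,6-trimethylcyclohex-1-en-1-yl)dodeca-5,9-dien-1-yn-3-ol
Product: 18 (S)-5-[(2E,6E)-3-(hydroxymethyl)-7-methyl-9-(2,6,6-trimethylcyclohex-1-en-1-yl)nona-2,6-dien-1-yl]-4-methylene-1,3-dioxolan-2-one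
Conditions: CO2 (1.0 MPa), AgOAc (10 mol%), DBU (0.5 equiv), toluene, 25 °C
Reagents that add atoms: carbon dioxide O=C=O
Why: Silver-catalysed carboxylative cyclisation of a propargylic alcohol: the carbonate anion formed from the secondary hydroxyl and CO2 adds 5-exo-dig to the silver-activated terminal alkyne and protodemetalation gives the exocyclic enol carbonate, while the primary hydroxyl can only form a reversible carbonate salt and C5 is not involved.

Step 12
Reactants: 18 (S)-5-[(2E,6E)-3-(hydroxymethyl)-7-methyl-9-(2,6,6-trimethylcyclohex-1-en-1-yl)nona-2,6-dien-1-yl]-4-methylene-1,3-dioxolan-2-one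
Product: 20 (S)-4-hydroxy-5-[(2E,6E)-3-(hydroxymethyl)-7-methyl-9-(2,6,6-trimethylcyclohex-1-en-1-yl)nona-2,6-dien-1-yl]furan-2(5H)-one, via potassium enolate 19 (not isolated)
Conditions: KOtBu (3.3 equiv), THF, −78 → 0 °C; then 1 M HCl, 0 °C
Reagents that add atoms: none
Why: tert-Butoxide adds to the cyclic carbonate carbonyl C2 of 18 and the tetrahedral intermediate expels the best leaving group, the enolate oxygen on C4, so the dioxolanone opens to 19, in which C2 stays on O1 as a tert-butyl carbonate and the methyl-ketone enolate is released regiospecifically at C3. The enolate carbon C3 then attacks C2 in a 5-exo-trig Claisen (Dieckmann-type) C-acylation, tert-butoxide leaves and the furanone ring O1–C2–C3–C4–C5 is closed through the new C2–C3 bond. The closest known reaction types are the regiospecific release of enolates from enol carbonates by alkoxides and the base-induced Claisen cyclisation of α-(alkoxycarbonyloxy) ketones and α-alkylidene cyclic carbonates to tetronic acids. No stereocentre is created, and C5 should keep its (S) configuration because the enolate arises by acyl cleavage on the C3 side and not by deprotonation, so the C5 hydrogen is never removed. The step needs C- over O-acylation: O-acylation only regenerates 18 and is reversible, whereas C-acylation is made irreversible by deprotonation of the acidic tetronic acid. Excess base also covers the free primary hydroxyl, whose alkoxide can only add to C2 and be expelled again in the Claisen step.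

Step 13
Reactants: 20 (S)-4-hydroxy-5-[(2E,6E)-3-(hydroxymethyl)-7-methyl-9-(2,6,6-trimethylcyclohex-1-en-1-yl)nona-2,6-dien-1-yl]furan-2(5H)-one
Product: 21 (S)-2-[(2E,6E)-3-(hydroxymethyl)-7-methyl-9-(2,6,6-trimethylcyclohex-1-en-1-yl)nona-2,6-dien-1-yl]-5-oxo-2,5-dihydrofuran-3-yl trifluoromethanesulfonate
Conditions: PhNTf2 (1.1 equiv), Et3N (1.2 equiv), CH2Cl2, 0 → 25 °C
Reagents that add atoms: N-phenylbis(trifluoromethanesulfonimide) O=S(=O)(C(F)(F)F)N(c1ccccc1)S(=O)(=O)C(F)(F)F
Why: Chemoselective O-sulfonylation of a vinylogous acid: only the tetronic acid is ionised by the amine, and the mild triflimide reagent should triflate this anion at the C4 oxygen but not the neutral primary alcohol.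

Step 14
Reactants: 21 (S)-2-[(2E,6E)-3-(hydroxymethyl)-7-methyl-9-(2,6,6-trimethylcyclohex-1-en-1-yl)nona-2,6-dien-1-yl]-5-oxo-2,5-dihydrofuran-3-yl trifluoromethanesulfonate
Product: 22 (S)-4-(hydroxymethyl)-5-[(2E,6E)-3-(hydroxymethyl)-7-methyl-9-(2,6,6-trimethylcyclohex-1-en-1-yl)nona-2,6-dien-1-yl]furan-2(5H)-one
Conditions: Bu3SnCH2OH (1.5 equiv), Pd(PPh3)4 (5 mol%), LiCl (3 equiv), 1,4-dioxane, 90 °C; aq. KF work-up
Reagents that add atoms: (tributylstannyl)methanol CCCC[Sn](CO)(CCCC)CCCC
Why: Stille coupling of the activated vinylogous acyl triflate under neutral conditions transfers the hydroxymethyl group to C4 with chloride assisting transmetalation, and the free hydroxyls, the lactone and the C5 stereocentre should be unaffected.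

Compound list
1 | dihydro-β-ionone [4-(2,6,6-trimethylcyclohex-1-en-1-yl)butan-2-one] | CC(=O)CCC1=C(C)CCCC1(C)C | starting material
2 | diethyl 4-(2,6,6-trimethylcyclohex-1-en-1-yl)but-1-en-2-yl phosphate (enol phosphate; not isolated) | C=C(OP(=O)(OCC)OCC)CCC1=C(C)CCCC1(C)C | intermediate
3 | 2-(but-3-yn-1-yl)-1,3,3-trimethylcyclohex-1-ene | C#CCCC1=C(C)CCCC1(C)C | intermediate
4 | dimethyl[(E)-2-methyl-4-(2,6,6-trimethylcyclohex-1-en-1-yl)but-1-en-1-yl]alumane (not isolated) | C[Al](C)/C=C(\C)CCC1=C(C)CCCC1(C)C | intermediate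
5 | (E)-4-methyl-6-(2,6,6-trimethylcyclohex-1-en-1-yl)hex-3-en-1-ol | OCC/C=C(\C)CCC1=C(C)CCCC1(C)C | intermediate
6 | 2-[(E)-6-iodo-3-methylhex-3-en-1-yl]-1,3,3-trimethylcyclohex-1-ene | ICC/C=C(\C)CCC1=C(C)CCCC1(C)C | intermediate
7 | ethyl (triphenylphosphoranylidene)acetate | CCOC(=O)C=P(c1ccccc1)(c1ccccc1)c1ccccc1 | starting material
8 | [(E)-1-ethoxy-6-methyl-1-oxo-8-(2,6,6-trimethylcyclohex-1-en-1-yl)oct-5-en-2-yl]triphenylphosphonium iodide (not isolated) | CCOC(=O)C(CC/C=C(\C)CCC1=C(C)CCCC1(C)C)[P+](c1ccccc1)(c1ccccc1)c1ccccc1.[I-] | intermediate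
9 | ethyl (E)-6-methyl-8-(2,6,6-trimethylcyclohex-1-en-1-yl)-2-(triphenylphosphoranylidene)oct-5-enoate | CCOC(=O)C(CC/C=C(\C)CCC1=C(C)CCCC1(C)C)=P(c1ccccc1)(c1ccccc1)c1ccccc1 | intermediate
10 | (S)-3-hydroxydihydrofuran-2(3H)-one [(S)-α-hydroxy-γ-butyrolactone] | O[C@H]1CCOC1=O | starting material
11 | (S)-3-(triethylsilyloxy)dihydrofuran-2(3H)-one | CC[Si](CC)(CC)O[C@H]1CCOC1=O | intermediate
12 | (3S)-3-(triethylsilyloxy)tetrahydrofuran-2-ol (anomer mixture) | CC[Si](CC)(CC)O[C@H]1CCOC1O | intermediate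
13 | (S)-3-(triethylsilyloxy)pent-4-yn-1-ol | C#C[C@H](CCO)O[Si](CC)(CC)CC | intermediate
14 | (S)-3-(triethylsilyloxy)pent-4-ynal | C#C[C@H](CC=O)O[Si](CC)(CC)CC | intermediate
15 | ethyl (2E,5S)-2-[(3E)-4-methyl-6-(2,6,6-trimethylcyclohex-1-en-1-yl)hex-3-en-1-yl]-5-(triethylsilyloxy)hept-2-en-6-ynoate | CCOC(=O)/C(CC/C=C(\C)CCC1=C(C)CCCC1(C)C)=C/C[C@@H](C#C)O[Si](CC)(CC)CC | intermediate
16 | (2E,5S)-2-[(3E)-4-methyl-6-(2,6,6-trimethylcyclohex-1-en-1-yl)hex-3-en-1-yl]-5-(triethylsilyloxy)hept-2-en-6-yn-1-ol (not isolated) | OC/C(CC/C=C(\C)CCC1=C(C)CCCC1(C)C)=C/C[C@@H](C#C)O[Si](CC)(CC)CC | intermediate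
17 | (3S,5E,9E)-6-(hydroxymethyl)-10-methyl-12-(2,6,6-trimethylcyclohex-1-en-1-yl)dodeca-5,9-dien-1-yn-3-ol | OC/C(CC/C=C(\C)CCC1=C(C)CCCC1(C)C)=C/C[C@@H](C#C)O | intermediate
18 | (S)-5-[(2E,6E)-3-(hydroxymethyl)-7-methyl-9-(2,6,6-trimethylcyclohex-1-en-1-yl)nona-2,6-dien-1-yl]-4-methylene-1,3-dioxolan-2-one | OC/C(CC/C=C(\C)CCC1=C(C)CCCC1(C)C)=C/C[C@@H]1OC(=O)OC1=C | intermediate
19 | dipotassium enolate-alkoxide of tert-butyl (3S,5E,9E)-6-(hydroxymethyl)-10-methyl-2-oxo-12-(2,6,6-trimethylcyclohex-1-en-1-yl)dodeca-5,9-dien-3-yl carbonate (not isolated) | [K+].[K+].[O-]C/C(CC/C=C(\C)CCC1=C(C)CCCC1(C)C)=C/C[C@H](OC(=O)OC(C)(C)C)C([O-])=C | intermediate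
20 | (S)-4-hydroxy-5-[(2E,6E)-3-(hydroxymethyl)-7-methyl-9-(2,6,6-trimethylcyclohex-1-en-1-yl)nona-2,6-dien-1-yl]furan-2(5H)-one | OC/C(CC/C=C(\C)CCC1=C(C)CCCC1(C)C)=C/C[C@@H]1OC(=O)C=C1O | intermediate
21 | (S)-2-[(2E,6E)-3-(hydroxymethyl)-7-methyl-9-(2,6,6-trimethylcyclohex-1-en-1-yl)nona-2,6-dien-1-yl]-5-oxo-2,5-dihydrofuran-3-yl trifluoromethanesulfonate | OC/C(CC/C=C(\C)CCC1=C(C)CCCC1(C)C)=C/C[C@@H]1OC(=O)C=C1OS(=O)(=O)C(F)(F)F | intermediate
22 | (S)-4-(hydroxymethyl)-5-[(2E,6E)-3-(hydroxymethyl)-7-methyl-9-(2,6,6-trimethylcyclohex-1-en-1-yl)nona-2,6-dien-1-yl]furan-2(5H)-one | CC1=C(CC/C(C)=C/CC/C(=C\C[C@@H]2OC(=O)C=C2CO)CO)C(C)(C)CCC1 | target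

Total step count: 14 steps.
Longest linear sequence: 10 steps (steps 1 to 4, then 9 to 14; the branch 5 to 8, then 9 to 14, is equally long).

Steps most likely to fail

Step 12 (key step). What may go wrong: proton transfer to the released enolate followed by re-enolisation towards C5, which would erode the C5 configuration or move the acyl group; or attack of alkoxide on the open-chain carbonate with loss of C2 before C-acylation. The fallback sets out from 18 and comes back at 20. It separates ring opening from C-acylation and makes the enolate by kinetic deprotonation with a non-nucleophilic amide base instead of by nucleophilic cleavage. Neutral methanolysis of 18 (MeOH, catalytic Et3N, 25 °C) should give the open-chain keto carbonate methyl (3S,5E,9E)-6-(hydroxymethyl)-10-methyl-2-oxo-12-(2,6,6-trimethylcyclohex-1-en-1-yl)dodeca-5,9-dien-3-yl carbonate F1. LiN(SiMe3)2 (3.2 equiv, THF, −78 °C) would then remove a methyl proton, and Dieckmann-type closure with loss of methoxide returns 20.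

Step 11. What may go wrong: slow carboxylative cyclisation of a secondary carbinol, and base-induced migration of the exocyclic double bond of 18 into the ring, which would erase the C5 stereocentre. The fallback sets out from 17 and comes back at 18; it uses no CO2 gas and no base in the cyclisation. The primary hydroxyl is silylated selectively (tBuMe2SiCl, imidazole, CH2Cl2, 0 °C) to (3S,5E,9E)-6-[(tert-butyldimethylsilyloxy)methyl]-10-methyl-12-(2,6,6-trimethylcyclohex-1-en-1-yl)dodeca-5,9-dien-1-yn-3-ol F2. Boc2O with DMAP converts the propargylic hydroxyl into tert-butyl (3S,5E,9E)-6-[(tert-butyldimethylsilyloxy)methyl]-10-methyl-12-(2,6,6-trimethylcyclohex-1-en-1-yl)dodeca-5,9-dien-1-yn-3-yl carbonate F3. Ph3PAuNTf2 (1 mol%, CH2Cl2, 25 °C) should then induce 5-exo-dig attack of the carbonate carbonyl oxygen on the gold-activated alkyne with loss of isobutene, giving (S)-5-[(2E,6E)-3-[(tert-butyldimethylsilyloxy)methyl]-7-methyl-9-(2,6,6-trimethylcyclohex-1-en-1-yl)nona-2,6-dien-1-yl]-4-methylene-1,3-dioxolan-2-one F4. HF·pyridine in THF removes the silyl group and returns 18.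

Step 14. What may go wrong: slow transfer of the sp3 hydroxymethyl group from tin, with competing hydrolysis or reduction of the sensitive vinylogous acyl triflate. The fallback sets out from 21 and comes back at 22; the one-carbon unit comes from carbon monoxide instead of the stannane. Palladium-catalysed reductive carbonylation (CO 1 atm, Pd(PPh3)4, Bu3SnH added slowly, THF, 50 °C) should give (S)-2-[(2E,6E)-3-(hydroxymethyl)-7-methyl-9-(2,6,6-trimethylcyclohex-1-en-1-yl)nona-2,6-dien-1-yl]-5-oxo-2,5-dihydrofuran-3-carbaldehyde F5. Its 1,2-reduction under Luche conditions (NaBH4, CeCl3·7H2O, MeOH, −78 °C) spares the lactone and gives 22.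

Further compounds
F1 | step 12 | methyl (3S,5E,9E)-6-(hydroxymethyl)-10-methyl-2-oxo-12-(2,6,6-trimethylcyclohex-1-en-1-yl)dodeca-5,9-dien-3-yl carbonate | OC/C(CC/C=C(\C)CCC1=C(C)CCCC1(C)C)=C/C[C@H](OC(=O)OC)C(C)=O
F2 | step 11 | (3S,5E,9E)-6-[(tert-butyldimethylsilyloxy)methyl]-10-methyl-12-(2,6,6-trimethylcyclohex-1-en-1-yl)dodeca-5,9-dien-1-yn-3-ol | CC(C)(C)[Si](C)(C)OC/C(CC/C=C(\C)CCC1=C(C)CCCC1(C)C)=C/C[C@@H](C#C)O
F3 | step 11 | tert-butyl (3S,5E,9E)-6-[(tert-butyldimethylsilyloxy)methyl]-10-methyl-12-(2,6,6-trimethylcyclohex-1-en-1-yl)dodeca-5,9-dien-1-yn-3-yl carbonate | CC(C)(C)[Si](C)(C)OC/C(CC/C=C(\C)CCC1=C(C)CCCC1(C)C)=C/C[C@@H](C#C)OC(=O)OC(C)(C)C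
F4 | step 11 | (S)-5-[(2E,6E)-3-[(tert-butyldimethylsilyloxy)methyl]-7-methyl-9-(2,6,6-trimethylcyclohex-1-en-1-yl)nona-2,6-dien-1-yl]-4-methylene-1,3-dioxolan-2-one | CC(C)(C)[Si](C)(C)OC/C(CC/C=C(\C)CCC1=C(C)CCCC1(C)C)=C/C[C@@H]1OC(=O)OC1=C
F5 | step 14 | (S)-2-[(2E,6E)-3-(hydroxymethyl)-7-methyl-9-(2,6,6-trimethylcyclohex-1-en-1-yl)nona-2,6-dien-1-yl]-5-oxo-2,5-dihydrofuran-3-carbaldehyde | OC/C(CC/C=C(\C)CCC1=C(C)CCCC1(C)C)=C/C[C@@H]1OC(=O)C=C1C=O
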